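The closed, stirred vessel holds electrophile with nucleophile in excess and a trace of protic impurity, and the recipes differ in equivalents of nucleophile.

| flask | electrophile | nucleophile | protic impurity | remark | time |
|---|---|---|---|---|---|
| maple | 0.10 M | 3.9 equiv | 2 mM | run made earlier |  |
| oak | 0.10 M | 10 equiv | 2 mM | run made earlier |  |
| green | 0.10 M | 3.00 equiv | 2.00 mM |  | 3.0 h |
| blue | 0.10 M | 4.50 equiv | 2.00 mM |  | 3.0 h |
| red | 0.10 M | 6.80 equiv | 2.00 mM |  | 3.0 h |

- maple (time / min: electrophile / %, target / %): 15.0: 66, 20; 40.0: 41, 42; 80.0: 21, 58; 120: 12, 65
- oak (time / min: electrophile / %, target / %): 30.0: 22, 68; 60.0: 8, 86; 90.0: 4, 92; 120: 0, 91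

(standard deviation of a reading: 2 percentage points)



- part of the electrophile that has reacted at the end, green
- part of the electrophile that has reacted at the end, blue
- part of the electrophile that has reacted at the end, red
- what raising the equivalents of nucleophile from its lowest to its highest value here does to the part of the electrophile that has reacted (changes below 5 percentage points count as none) (it falls / no change / it rises)

Target forms as electrophile meets nucleophile, so its rate is taken as k · c(electrophile) · c(nucleophile). The first oak interval reads k, because the nucleophile charged there, 1.00 M, stands far above the electrophile. Over 30.0 min the electrophile falls to 22%, so its logarithmic mean and then k follow: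

mean electrophile = (charge − rest) / ln(charge / rest) = 51.5% of charge

k = target share / (mean share · c(nucleophile) · t) = 2.64 M⁻¹ h⁻¹

This k, the target constant, is a reading and carries the scatter of oak. With c(nucleophile) held at its charge the rate becomes pseudo-first-order and integrates in closed form:

electrophile left = exp(−k · c(nucleophile) · t)

The weak link is that this line sends electrophile one way at a nucleophile level that stays put, whereas maple at 120 min has 23.0% of its charge in neither column. So the line is tried on maple, which gave k nothing: at 15.0 min it leaves 77.3% against a reading of 66%, a gap far beyond the scatter of 2 percentage points, while at 120 min it leaves 12.8% against a reading of 12%, a gap inside that scatter. The line thus fails on early maple and meets late maple without accounting for the material in neither column, so what it gives is a rough estimate and no proven result; with that warning, the part reacted at 3.0 h comes out as: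

green 90.7%, blue 97.2%, red 99.5%

From green to red that is a rise of 8.8 points, more than the 5 points that counts.

The forecast commits to 92%, 97% and 99.5%, and says it rises: “Conversion therefore rises by roughly 7 points, close to the threshold but above it.” At green it stands 1.3 points above the exponential.

The part reacted in the flask stands at 90.6%, 96.2% and 99.2% for green, blue and red, and from green to red it rises by 8.6 points. At 1.50 h green held 23.6% electrophile, with 26.5% of the charge in self-condensation product. The same k gives 30.5% left at that time, and 9.29% at 3.00 h against the 9.43% that stood in green.

    electrophile + nucleophile → acid set free + target (k = 2.80 M⁻¹ h⁻¹)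
    nucleophile + protic impurity → quenched reagent (k = 403 M⁻¹ h⁻¹)
    nucleophile + acid set free ⇌ protonated nucleophile, settled at all times (K = 26600 M⁻¹)
    2 electrophile → self-condensation product (k = 3.18 M⁻¹ h⁻¹)

A neighbour of red, charged with 0.025 M of electrophile at the same equivalents and time, gets 74.0% reacted from k. The flask gives 77.2%.

All runs were computed from invented constants; the scatter is artificial.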